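## Retrosynthetic overview
1. The only ring closure is the C7–O bond of the tetrahydrofuran. It comes from oxidative 5-exo etherification of the C2-symmetric (8R,8′R)-diol **11**: dehydrogenation gives a p-quinone methide, the free 9′-OH adds to it, and C7 ends up trans to the C8 CH₂OH.
2. Diol **11** comes from reducing the dialdehyde **9**. The same reduction removes the two aryl pivalates.
3. Both C8 and C8′ are set in one operation by an enantioselective organocatalytic oxidative homocoupling of the 3-arylpropanal **6**, which proceeds through an enamine radical cation.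
4. Aldehyde **6** comes from sinapaldehyde (**1**) by phenol pivaloylation and organocatalytic conjugate transfer hydrogenation.

Assumption: the (S)-diarylprolinol silyl ether gives (R) α-centres. This follows the facial sense of its enamine α-functionalisations, for example the (2R) centre of Hayashi's syn Michael adducts. The CIP priority pattern at the new centres (CHO > new C–C partner > CH₂Ar > H) is the same as in those adducts.

## Route

**Step 1**
Reactants: **1** sinapaldehyde; **2** pivaloyl chloride
Product: **3** 2,6-dimethoxy-4-[(E)-3-oxoprop-1-enyl]phenyl pivalate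
Conditions: **2** (1.2 equiv), Et₃N, cat. DMAP, CH₂Cl₂, 0 °C → rt
Reagents that add atoms: pivaloyl chloride, CC(C)(C)C(=O)Cl
Why: DMAP-catalysed chemoselective O-acylation of the phenol gives a robust, hindered ester that survives the amine catalysis and aminium oxidant later and is removed by hydride at the end.

**Step 2**
Reactants: **3** pivalate enal; **4** Hantzsch ester; **5** dibenzylammonium trifluoroacetate
Product: **6** 2,6-dimethoxy-4-(3-oxopropyl)phenyl pivalate
Conditions: **4** (1.1 equiv), **5** (10 mol%), CH₂Cl₂, 25 °C
Reagents that add atoms: none
Why: Iminium-catalysed conjugate transfer hydrogenation (List/MacMillan type) reduces only the C=C bond, and no stereocentre is formed.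

**Step 3**
Reactants: **6** aryl-propanal (2 equiv); **7** (S)-diphenylprolinol TMS ether; **8** tris(4-bromophenyl)aminium hexachloroantimonate
Product: **9** (2R,3R)-2,3-bis[4-(pivaloyloxy)-3,5-dimethoxybenzyl]butanedial
Conditions: **7** (20 mol%), **8** (2.2 equiv), NaHCO₃ (3 equiv), CH₂Cl₂/MeCN, –40 °C; then pH 7 aqueous work-up; crude used directly in Step 4
Reagents that add atoms: none
Why: Proposed new method: **7** condenses with **6** to give an enamine, which **8** oxidises by one electron to an enamine radical cation. A second enamine attacks the α-carbon of the radical cation, closing C8–C8′. Oxidation of the resulting distonic radical cation and loss of two protons (taken up by NaHCO₃) gives the bis-iminium, which hydrolyses to **9**. The catalyst shields one face of each partner. The same-handed catalyst should therefore set both centres in the same sense, giving the C2-symmetric (R,R) dialdehyde rather than the meso isomer. The closest known reactions are MacMillan SOMO α-functionalisation, which uses the same enamine radical cation with a π-nucleophile, and oxidative homocoupling of chiral enolates.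

**Step 4**
Reactants: **9** dialdehyde; **10** lithium aluminium hydride
Product: **11** (2R,3R)-2,3-bis(4-hydroxy-3,5-dimethoxybenzyl)butane-1,4-diol
Conditions: **10** (6 equiv), THF, 0 °C → 60 °C; Rochelle salt work-up; chromatography to remove any meso diol
Reagents that add atoms: none (LiAlH₄ only delivers H)
Why: Hydride reduction of both aldehydes, applied to the crude dialdehyde at once to avoid α-epimerisation, also cleaves the two aryl pivalates. No stereocentre is touched, and the C2-symmetric diol is separated from any meso isomer at this stable stage.

**Step 5**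
Reactants: **11** diol; **12** DDQ
Product: **13** (+)-(7S,8R,8′R)-5,5′-dimethoxylariciresinol (target)
Conditions: **12** (1.05 equiv), anhydrous CH₂Cl₂, 4 Å MS, 0 °C → rt, 1 h; then aq. NaHCO₃
Reagents that add atoms: none
Why: DDQ dehydrogenates a 4-hydroxybenzylic C7–H to the p-quinone methide (hydride abstraction, then loss of the phenolic proton). The 9′-OH of the other arm adds 5-exo in an intramolecular 1,6-addition. The C8 stereocentre controls the new C7 centre, and the trans-2,3-disubstituted tetrahydrofuran (aryl trans to the C8 CH₂OH) is favoured. C8 and C8′ are not involved and retain the 8R,8′R configuration, which fixes the 8,8′-cis relationship. Any 7,8-cis isomer is removed by chromatography.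

## Compound list
1 | sinapaldehyde, (E)-3-(4-hydroxy-3,5-dimethoxyphenyl)propenal | COc1cc(/C=C/C=O)cc(OC)c1O | starting material
2 | pivaloyl chloride | CC(C)(C)C(=O)Cl | starting material
3 | 2,6-dimethoxy-4-[(E)-3-oxoprop-1-enyl]phenyl pivalate | COc1cc(/C=C/C=O)cc(OC)c1OC(=O)C(C)(C)C | intermediate
4 | Hantzsch ester, diethyl 2,6-dimethyl-1,4-dihydropyridine-3,5-dicarboxylate | CCOC(=O)C1=C(C)NC(C)=C(C1)C(=O)OCC | starting material
5 | dibenzylammonium trifluoroacetate | [O-]C(=O)C(F)(F)F.c1ccc(C[NH2+]Cc2ccccc2)cc1 | starting material
6 | 2,6-dimethoxy-4-(3-oxopropyl)phenyl pivalate | COc1cc(CCC=O)cc(OC)c1OC(=O)C(C)(C)C | intermediate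
7 | (S)-diphenylprolinol trimethylsilyl ether | C[Si](C)(C)OC(c1ccccc1)(c1ccccc1)[C@@H]1CCCN1 | starting material
8 | tris(4-bromophenyl)aminium hexachloroantimonate (radical cation salt) | Brc1ccc(cc1)[N+](c1ccc(Br)cc1)c1ccc(Br)cc1.Cl[Sb-](Cl)(Cl)(Cl)(Cl)Cl | starting material
9 | (2R,3R)-2,3-bis[4-(pivaloyloxy)-3,5-dimethoxybenzyl]butanedial | O=C[C@H](Cc1cc(OC)c(OC(=O)C(C)(C)C)c(OC)c1)[C@H](C=O)Cc1cc(OC)c(OC(=O)C(C)(C)C)c(OC)c1 | intermediate
10 | lithium aluminium hydride | [Li+].[AlH4-] | starting material
11 | (2R,3R)-2,3-bis(4-hydroxy-3,5-dimethoxybenzyl)butane-1,4-diol | OC[C@H](Cc1cc(OC)c(O)c(OC)c1)[C@H](CO)Cc1cc(OC)c(O)c(OC)c1 | intermediate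
12 | DDQ, 2,3-dichloro-5,6-dicyano-1,4-benzoquinone | O=C1C(Cl)=C(Cl)C(=O)C(C#N)=C1C#N | starting material
13 | (+)-(7S,8R,8′R)-5,5′-dimethoxylariciresinol | COc1cc(C[C@H]2CO[C@H](c3cc(OC)c(O)c(OC)c3)[C@H]2CO)cc(OC)c1O | target

## Totals
Total steps: 5. Longest linear sequence: 5, from sinapaldehyde.

## Three steps most likely to fail
1. **Step 3 (proposed new step).** The radical cation may lose a benzylic β-H to give the enal. The amine catalyst may be oxidised by the aminium salt. The C2/meso selectivity and the enantioselectivity are unproven.
   - Fallback (known chemistry): use Hayashi–Jørgensen enamine Michael addition of **6** to a nitroalkene.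
     - Make the nitroalkene ArCH₂CH=CHNO₂ (Ar = 4-pivaloyloxy-3,5-dimethoxyphenyl) from the arylacetaldehyde by Henry reaction with MeNO₂ and dehydration. The arylacetaldehyde comes from DMP oxidation of the 2-arylethanol.
     - Add **6** to the nitroalkene with (S)-**7** and an acid co-catalyst. This gives the syn (2R,3R) γ-nitroaldehyde OHC–CH(CH₂Ar)–CH(CH₂Ar)–CH₂NO₂.
     - Reduce the aldehyde (NaBH₄), convert the nitro group to the aldehyde by a Nef reaction (NaOMe, then aqueous TiCl₃/NH₄OAc), and finish with LiAlH₄ to reduce the aldehyde and cleave the pivalates, giving **11**.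
2. **Step 5.** DDQ may over-oxidise the product's benzylic ether, the quinone methide may isomerise to the styrene instead of cyclising, or the 7,8-trans selectivity may be poor.
   - Fallback: reduce **9** with NaBH₄ so the pivalates stay on, then cyclise by Suárez alkoxy-radical 1,5-HAT etherification (PhI(OAc)₂, I₂, hν) at C7–H. Remove the pivalates with LiAlH₄ last.
3. **Step 2.** The electron-rich cinnamaldehyde iminium is a poor hydride acceptor, so conjugate reduction may be sluggish.
   - Fallback: start instead from commercial 3-(4-hydroxy-3,5-dimethoxyphenyl)propanoic acid. Make the methyl ester, protect the phenol with PivCl, and reduce the ester to aldehyde **6** with DIBAL-H at –78 °C.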